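**Retrosynthetic overview**
1. Ring E (azacyclononane) is closed last by intramolecular N‑alkylation of the ring‑D lactam at C19; the C2–C18 bond and both side‑chain stereocentres come from an Evans syn‑aldol on a tetracyclic aldehyde.
2. Ring A is closed at C14–C15 by palladium‑catalysed allylic alkylation of a tethered malonate (C15 set by CBS reduction); ring B comes from carbonylative Stille coupling and Nazarov cyclisation on the ring‑C ketone.
3. Ring C is closed by Dieckmann‑type acylation of the ring‑D lactam enolate, which makes C8 a bridgehead; C8 is then quaternised by Michael addition to dimethyl methylidenemalonate.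
4. The ring‑D lactam with quaternary C5 comes from a pyrrolidinone template (trans‑selective alkylation, reductive opening, re‑lactamisation).
5. Key union: the C5–C6 bond is made by an intermolecular enamine‑catalysed Michael addition of aldehyde 8 to nitroalkene 5, which sets C6 and with it all absolute stereochemistry. Ring order: pyrrolidinone template, D, C, B, A, E.

Assumption: atom labels follow the usual Daphniphyllum numbering of the target (C1 lactam C=O, C2 carbinol, C5 and C8 quaternary, C6 and C15 ring‑fusion CH, C7 and C19 NCH2, C9=C10 alkene, C14 ester‑bearing CH, C18 CHMe, C21 CH2OAc); rings are A (C8‑C13‑C14‑C15‑C9), B (C9‑C10‑C17‑C16‑C15), C (cycloheptene), D (δ‑lactam), E (azacyclononane); TBDPS = tert‑butyldiphenylsilyl, SEM = 2‑(trimethylsilyl)ethoxymethyl, TBS = tert‑butyldimethylsilyl, Bn = benzyl.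

**Route**

Step 1
Reactants: 1 hex-5-en-1-ol
Product: 2 hex-5-enal
Conditions: TEMPO (2,2,6,6-tetramethylpiperidin-1-oxyl, 10 mol %), PhI(OAc)2, CH2Cl2, rt
Reagents that add atoms: none
Why: Oxoammonium (TEMPO/PhI(OAc)2) oxidation stops at the aldehyde and leaves the terminal alkene untouched.

Step 2
Reactants: 2 hex-5-enal; 3 nitromethane
Product: 5 (E)-1-nitrohepta-1,6-diene, via nitro alcohol 4 (not isolated)
Conditions: MeNO2 (5 equiv), KOtBu (5 mol %), THF/t-BuOH, 0 °C; then MeSO2Cl, Et3N, CH2Cl2, 0 °C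
Reagents that add atoms: none
Why: Henry (nitroaldol) addition followed by E1cB elimination of the mesylate gives the thermodynamically preferred E-nitroalkene.

Step 3
Reactants: 6 pentane-1,5-diol
Product: 7 5-[(tert-butyldiphenylsilyl)oxy]pentan-1-ol
Conditions: NaH (1.0 equiv), THF, rt; then t-BuPh2SiCl (1.0 equiv)
Reagents that add atoms: tert-butyl(chloro)diphenylsilane CC(C)(C)[Si](Cl)(c1ccccc1)c1ccccc1
Why: O-silylation of the sparingly soluble monosodium alkoxide (McDougal monoprotection) gives the mono-ether of the symmetrical diol.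

Step 4
Reactants: 7 5-[(tert-butyldiphenylsilyl)oxy]pentan-1-ol
Product: 8 5-[(tert-butyldiphenylsilyl)oxy]pentanal
Conditions: TEMPO (10 mol %), PhI(OAc)2, CH2Cl2, rt
Reagents that add atoms: none
Why: The same oxoammonium oxidation gives the aldehyde without over-oxidation or silyl loss.

Step 5
Reactants: 8 5-[(tert-butyldiphenylsilyl)oxy]pentanal; 5 (E)-1-nitrohepta-1,6-diene
Product: 9 (2S,3S)-2-{3-[(tert-butyldiphenylsilyl)oxy]propyl}-3-(nitromethyl)oct-7-enal
Conditions: (R)-2-[diphenyl(trimethylsilyloxy)methyl]pyrrolidine (10 mol %), 4-nitrophenol (10 mol %), toluene, 0 °C to rt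
Reagents that add atoms: none
Why: In this intermolecular enamine-catalysed Michael addition (Hayashi–Jørgensen conditions) the enamine of 8, shielded on one face by the diphenyl(silyloxy)methyl group, adds to the nitroalkene to give the syn adduct with C6 fixed as S, while the C5 centre formed here is re-made in Step 9.

Step 6
Reactants: 9 the Michael adduct
Product: 11 methyl (2S,3S)-2-{3-[(tert-butyldiphenylsilyl)oxy]propyl}-3-(nitromethyl)oct-7-enoate, via carboxylic acid 10 (not isolated)
Conditions: NaClO2, NaH2PO4, 2-methylbut-2-ene, t-BuOH/H2O, 0 °C; then Me3SiCHN2, MeOH/PhMe, 0 °C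
Reagents that add atoms: sodium chlorite [Na+].[O-]Cl=O; (trimethylsilyl)diazomethane C[Si](C)(C)C=[N+]=[N-]
Why: Pinnick oxidation followed by diazoalkane O-methylation converts the aldehyde into the ester under conditions that spare the alkene, the nitro group and the silyl ether.

Step 7
Reactants: 11 the nitro ester
Product: 13 (3S,4S)-3-{3-[(tert-butyldiphenylsilyl)oxy]propyl}-4-(pent-4-en-1-yl)pyrrolidin-2-one (trans), via amino ester 12 (not isolated)
Conditions: Zn dust, AcOH/EtOH, 40 °C; then aq. K2CO3, rt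
Reagents that add atoms: none
Why: Dissolving-metal reduction of the nitro group gives the amine, which lactamises 5-exo onto the ester to give the pyrrolidinone used as a stereochemical template.

Step 8
Reactants: 13 the pyrrolidinone
Product: 14 tert-butyl (3S,4S)-3-{3-[(tert-butyldiphenylsilyl)oxy]propyl}-2-oxo-4-(pent-4-en-1-yl)pyrrolidine-1-carboxylate
Conditions: Boc2O, DMAP (10 mol %), Et3N, MeCN, rt
Reagents that add atoms: di-tert-butyl dicarbonate CC(C)(C)OC(=O)OC(=O)OC(C)(C)C
Why: N-acylation (Boc protection) acidifies the C5–H and activates the lactam carbonyl for the later reductive opening.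

Step 9
Reactants: 14 the N-Boc pyrrolidinone; 15 tert-butyl bromoacetate
Product: 16 tert-butyl (3S,4S)-3-(2-tert-butoxy-2-oxoethyl)-3-{3-[(tert-butyldiphenylsilyl)oxy]propyl}-2-oxo-4-(pent-4-en-1-yl)pyrrolidine-1-carboxylate
Conditions: LiN(SiMe3)2 (1.1 equiv), THF, −78 °C; then 15, −78 to −40 °C
Reagents that add atoms: none
Why: Alkylation of the lactam lithium enolate occurs anti to the adjacent C6 pentenyl group, so quaternary C5 forms with the acetate arm trans and the silyloxypropyl chain cis to that group, which is the C5/C6 relationship of the target.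

Step 10
Reactants: 16 the dialkylated N-Boc pyrrolidinone
Product: 17 tert-butyl (3S,4S)-4-{[(tert-butoxycarbonyl)amino]methyl}-3-{3-[(tert-butyldiphenylsilyl)oxy]propyl}-3-(hydroxymethyl)non-8-enoate
Conditions: LiBH4, THF, 0 °C to rt
Reagents that add atoms: none
Why: The imide-like N-Boc lactam carbonyl undergoes reductive ring opening to the carbamate alcohol (C21 becomes CH2OH) while the tert-butyl ester is not reduced.

Step 11
Reactants: 17 the Boc-amino alcohol ester
Product: 19 (4S,5S)-4-{3-[(tert-butyldiphenylsilyl)oxy]propyl}-4-(hydroxymethyl)-5-(pent-4-en-1-yl)piperidin-2-one, via amino acid 18 (not isolated)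
Conditions: CF3CO2H/CH2Cl2 (1:3), rt; evaporate; then EDC·HCl, HOBt, iPr2NEt, CH2Cl2, rt
Reagents that add atoms: none
Why: Acidolysis removes Boc and the tert-butyl ester, and carbodiimide activation then gives the six-membered lactam (ring D) because the amine is acylated far faster than the neopentyl alcohol.

Step 12
Reactants: 19 the hydroxy lactam
Product: 20 (4S,5S)-4-[(benzyloxy)methyl]-4-{3-[(tert-butyldiphenylsilyl)oxy]propyl}-5-(pent-4-en-1-yl)piperidin-2-one
Conditions: BnOC(=NH)CCl3, CF3SO3H (5 mol %), CH2Cl2/cyclohexane, 0 °C to rt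
Reagents that add atoms: benzyl 2,2,2-trichloroacetimidate N=C(OCc1ccccc1)C(Cl)(Cl)Cl
Why: Acid-catalysed imidate benzylation etherifies the alcohol without touching the lactam N–H, which a basic Williamson benzylation would alkylate.

Step 13
Reactants: 20 the benzyl ether lactam
Product: 21 (4S,5S)-4-[(benzyloxy)methyl]-4-{3-[(tert-butyldiphenylsilyl)oxy]propyl}-5-(pent-4-en-1-yl)-1-{[2-(trimethylsilyl)ethoxy]methyl}piperidin-2-one
Conditions: NaH, THF/DMF, 0 °C; then Me3SiCH2CH2OCH2Cl
Reagents that add atoms: 2-(trimethylsilyl)ethoxymethyl chloride C[Si](C)(C)CCOCCl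
Why: N-alkylation of the sodium lactamate installs a base-stable SEM group that survives the enolate steps and is removed by Lewis acid in Step 20.

Step 14
Reactants: 21 the N-SEM lactam
Product: 22 methyl 4-[(3S,4S)-4-[(benzyloxy)methyl]-4-{3-[(tert-butyldiphenylsilyl)oxy]propyl}-6-oxo-1-{[2-(trimethylsilyl)ethoxy]methyl}piperidin-3-yl]butanoate
Conditions: O3, NaOH (2.5 M in MeOH), CH2Cl2, −78 °C (Sudan red end point)
Reagents that add atoms: ozone [O-][O+]=O; methanol CO
Why: Marshall ozonolysis in methanolic NaOH cleaves the terminal alkene and oxidises the aldehyde hemiacetal in situ to the methyl ester.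

Step 15
Reactants: 22 the lactam ester
Product: 23 (1S,6S,10R)-10-[(benzyloxy)methyl]-10-{3-[(tert-butyldiphenylsilyl)oxy]propyl}-8-{[2-(trimethylsilyl)ethoxy]methyl}-8-azabicyclo[4.3.1]decane-2,9-dione
Conditions: KOtBu (2.5 equiv), THF (0.01 M), 0 °C to rt; AcOH quench
Reagents that add atoms: none
Why: In this Dieckmann-type intramolecular Claisen condensation only the lactam enolate has an electrophile within reach, the product is drained as its β-keto-lactam enolate, and ring C closes with C8 as a bridgehead whose configuration is dictated by C6.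

Step 16
Reactants: 24 dimethyl malonate; 25 paraformaldehyde
Product: 26 dimethyl methylidenemalonate
Conditions: Cu(OAc)2 (cat.), KOAc (cat.), AcOH, 100 °C; distil and use fresh
Reagents that add atoms: none
Why: Knoevenagel condensation with formaldehyde gives the doubly activated Michael acceptor.

Step 17
Reactants: 23 the bridged keto-lactam; 26 dimethyl methylidenemalonate
Product: 27 dimethyl 2-{[(1S,6S,10R)-2,9-dioxo-8-azabicyclo[4.3.1]decan-1-yl]methyl}propanedioate carrying the C10 and N8 substituents of 23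
Conditions: K2CO3 (20 mol %), MeCN, 0 °C, slow addition of 26
Reagents that add atoms: none
Why: Michael addition of the β-keto-lactam carbanion (its enolate double bond lies in the four-carbon bridge, so enolisation is allowed) can only occur on the exo face of bridgehead C8, which therefore becomes quaternary as a single isomer.

Step 18
Reactants: 27 the Michael adduct
Product: 28 enol triflate of 27 (C9–OSO2CF3 with C9=C10)
Conditions: KN(SiMe3)2 (2.2 equiv), THF, −78 °C; then PhN(SO2CF3)2, −78 to 0 °C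
Reagents that add atoms: N-phenylbis(trifluoromethanesulfonimide) O=S(=O)(N(c1ccccc1)S(=O)(=O)C(F)(F)F)C(F)(F)F
Why: Because C8 is quaternary the ketone can enolise only toward C10, so O-sulfonylation gives one enol triflate regioisomer while the malonate is masked as its potassium enolate.

Step 19
Reactants: 28 the enol triflate; 29 carbon monoxide; 30 tributyl(vinyl)stannane
Product: 31 cross-conjugated dienone (C9 of the cycloheptene carries a prop-2-enoyl group)
Conditions: Pd(PPh3)4 (5 mol %), LiCl (3 equiv), CO (3 atm), THF, 55 °C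
Reagents that add atoms: none
Why: Carbonylative Stille coupling (oxidative addition, CO insertion, vinyl transfer) turns the alkenyl triflate into the divinyl ketone needed for the Nazarov reaction.

Step 20
Reactants: 31 the dienone
Product: 33 tricyclic enone (rings B, C and D; C15 ketone conjugated to C9=C10; free lactam N–H), via N-hydroxymethyl lactam 32 (not isolated)
Conditions: BF3·OEt2 (4 equiv), ClCH2CH2Cl, 0 °C to rt; then K2CO3, MeOH, rt
Reagents that add atoms: none
Why: Lewis-acid Nazarov cyclisation (4π conrotatory closure joining C10 to C17) followed by proton loss from C10 gives the more substituted ring-fusion enone without a new stereocentre, and BF3 also cleaves the SEM group, whose N-CH2OH remnant is discharged by methanolic K2CO3.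

Step 21
Reactants: 33 the tricyclic enone
Product: 34 (15S)-allylic alcohol
Conditions: (R)-2-methyl-CBS-oxazaborolidine [(R)-1-methyl-3,3-diphenyltetrahydro-1H,3H-pyrrolo[1,2-c][1,3,2]oxazaborole] (0.5 equiv), catecholborane (3 equiv), toluene, −60 °C
Reagents that add atoms: none
Why: Corey–Bakshi–Shibata reduction is reagent-controlled and, with the α-substituted alkenyl group as the large substituent, delivers hydride to give the 15S carbinol by 1,2-reduction only.

Step 22
Reactants: 34 the allylic alcohol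
Product: 35 (15S)-allylic methyl carbonate
Conditions: ClCO2Me, pyridine, DMAP (10 mol %), CH2Cl2, 0 °C
Reagents that add atoms: methyl chloroformate COC(=O)Cl
Why: O-acylation gives a carbonate leaving group that liberates its own methoxide base on ionisation, and the lactam N–H is not acylated under these conditions.

Step 23
Reactants: 35 the allylic carbonate
Product: 36 tetracyclic gem-diester (ring A closed; C14 bears two CO2Me; C15 as in the target)
Conditions: Pd2(dba)3·CHCl3 (2.5 mol %), dppe (6 mol %), THF, 40 °C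
Reagents that add atoms: none
Why: In this Tsuji–Trost allylic alkylation zerovalent palladium ionises anti to the carbonate and the soft malonate attacks anti to palladium at the less substituted terminus C15 (not the fully substituted C10), so the C14–C15 bond forms with net retention and C15 takes the target configuration.

Step 24
Reactants: 36 the gem-diester
Product: 37 tetracyclic mono-ester, mixture of C14 epimers
Conditions: LiCl, H2O, Me2SO, 150 °C
Reagents that add atoms: none
Why: Krapcho dealkoxycarbonylation removes one ester under neutral conditions that tolerate the lactam, alkene and ethers.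

Step 25
Reactants: 37 the mono-ester epimers
Product: 38 tetracyclic ester with C14 as in the target (CO2Me cis to C16 and to C5)
Conditions: LiN(iPr)2 (2.3 equiv), THF, −78 °C; then AcOH in THF, −78 °C
Reagents that add atoms: none
Why: Kinetic protonation of the ester enolate takes place on the open convex face of ring A, anti to both C16 and the C5 bridge, which places the ester on the concave face as the target requires.

Step 26
Reactants: 38 the TBDPS ether
Product: 39 primary alcohol (C2–OH)
Conditions: Bu4NF, AcOH, THF, rt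
Reagents that add atoms: none
Why: Fluoride desilylation buffered with acetic acid frees the chain-end alcohol without epimerising C14.

Step 27
Reactants: 39 the primary alcohol
Product: 40 tetracyclic aldehyde (C2 = CHO)
Conditions: TEMPO (10 mol %), PhI(OAc)2, CH2Cl2, rt
Reagents that add atoms: none
Why: Oxoammonium oxidation gives the aldehyde and leaves the lactam and the tetrasubstituted alkene alone.

Step 28
Reactants: 40 the aldehyde; 41 (S)-4-benzyl-3-propanoyl-1,3-oxazolidin-2-one
Product: 42 syn-aldol adduct (C2 R, C18 S; N-acyl oxazolidinone at C19)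
Conditions: 41 (1.5 equiv), Bu2BOSO2CF3, iPr2NEt, CH2Cl2, −78 to 0 °C; then 40, −78 to 0 °C; pH 7 buffer, MeOH, 30 % H2O2
Reagents that add atoms: none
Why: In this Evans syn-aldol the Z-boron enolate reacts through a Zimmerman–Traxler chair whose face is fixed by the (S)-benzyl auxiliary, so the C2–C18 bond forms with the C2 hydroxyl and C18 methyl arranged as in the target regardless of the remote core stereocentres.

Step 29
Reactants: 42 the aldol adduct
Product: 43 C2 TBS ether
Conditions: t-BuMe2SiOSO2CF3, 2,6-lutidine, CH2Cl2, −78 to 0 °C; aq. NaHCO3 work-up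
Reagents that add atoms: tert-butyldimethylsilyl trifluoromethanesulfonate CC(C)(C)[Si](C)(C)OS(=O)(=O)C(F)(F)F
Why: Silylation blocks retro-aldol and later oxetane formation, and any silylation of the lactam is reversed on aqueous work-up.

Step 30
Reactants: 43 the silylated imide
Product: 44 primary alcohol at C19
Conditions: NaBH4, THF/H2O (4:1), 0 °C to rt
Reagents that add atoms: none
Why: Borohydride reduces the activated exocyclic imide carbonyl to the alcohol and releases the auxiliary while the hindered methyl ester and the lactam survive.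

Step 31
Reactants: 44 the C19 alcohol
Product: 45 C19 methanesulfonate
Conditions: MeSO2Cl, Et3N, CH2Cl2, 0 °C
Reagents that add atoms: methanesulfonyl chloride CS(=O)(=O)Cl
Why: O-sulfonylation activates C19 for displacement and the lactam N–H is not sulfonylated.

Step 32
Reactants: 45 the mesylate
Product: 46 pentacyclic lactam (ring E closed; C21 OBn, C2 OTBS)
Conditions: Cs2CO3, Bu4NI (20 mol %), DMF (2 mM), 60 °C
Reagents that add atoms: none
Why: Intramolecular SN2 N-alkylation of the lactam (iodide formed in situ, high dilution) closes the nine-membered ring because the C5 side chain is held over ring D, and the mild carbonate base does not epimerise C14.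

Step 33
Reactants: 46 the benzyl ether
Product: 47 C21 primary alcohol
Conditions: H2 (1 atm), Pd(OH)2/C, EtOAc, rt
Reagents that add atoms: none
Why: Hydrogenolysis removes the benzyl group while the hindered tetrasubstituted C9=C10 alkene is not hydrogenated.

Step 34
Reactants: 47 the C21 alcohol
Product: 48 C21 acetate (C2 OTBS)
Conditions: Ac2O, pyridine, DMAP (5 mol %), CH2Cl2, rt
Reagents that add atoms: acetic anhydride CC(=O)OC(C)=O
Why: DMAP-catalysed acylation esterifies the only free hydroxyl.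

Step 35
Reactants: 48 the silyl ether acetate
Product: 49 target CNP0296366.1
Conditions: HF·pyridine, THF/pyridine, 0 °C to rt
Reagents that add atoms: none
Why: Buffered fluoride desilylation frees the C2 hydroxyl without cleaving or migrating the remote acetate.

**Compound list**

1 | hex-5-en-1-ol | OCCCCC=C | starting material
2 | hex-5-enal | O=CCCCC=C | intermediate
3 | nitromethane | C[N+](=O)[O-] | starting material
4 | 1-nitrohept-6-en-2-ol (racemic, not isolated) | OC(CCCC=C)C[N+](=O)[O-] | intermediate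
5 | (E)-1-nitrohepta-1,6-diene | C=CCCC/C=C/[N+](=O)[O-] | intermediate
6 | pentane-1,5-diol | OCCCCCO | starting material
7 | 5-[(tert-butyldiphenylsilyl)oxy]pentan-1-ol | OCCCCCO[Si](c1ccccc1)(c2ccccc2)C(C)(C)C | intermediate
8 | 5-[(tert-butyldiphenylsilyl)oxy]pentanal | O=CCCCCO[Si](c1ccccc1)(c2ccccc2)C(C)(C)C | intermediate
9 | (2S,3S)-2-{3-[(TBDPS)oxy]propyl}-3-(nitromethyl)oct-7-enal | O=C[C@@H](CCCO[Si](c1ccccc1)(c2ccccc2)C(C)(C)C)[C@H](CCCC=C)C[N+](=O)[O-] | intermediate
10 | (2S,3S)-2-{3-[(TBDPS)oxy]propyl}-3-(nitromethyl)oct-7-enoic acid (not isolated) | OC(=O)[C@@H](CCCO[Si](c1ccccc1)(c2ccccc2)C(C)(C)C)[C@H](CCCC=C)C[N+](=O)[O-] | intermediate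
11 | methyl (2S,3S)-2-{3-[(TBDPS)oxy]propyl}-3-(nitromethyl)oct-7-enoate | COC(=O)[C@@H](CCCO[Si](c1ccccc1)(c2ccccc2)C(C)(C)C)[C@H](CCCC=C)C[N+](=O)[O-] | intermediate
12 | methyl (2S,3S)-3-(aminomethyl)-2-{3-[(TBDPS)oxy]propyl}oct-7-enoate (not isolated) | COC(=O)[C@@H](CCCO[Si](c1ccccc1)(c2ccccc2)C(C)(C)C)[C@H](CCCC=C)CN | intermediate
13 | (3S,4S)-3-{3-[(TBDPS)oxy]propyl}-4-(pent-4-en-1-yl)pyrrolidin-2-one | O=C1NC[C@@H](CCCC=C)[C@@H]1CCCO[Si](c2ccccc2)(c3ccccc3)C(C)(C)C | intermediate
14 | tert-butyl (3S,4S)-3-{3-[(TBDPS)oxy]propyl}-2-oxo-4-(pent-4-en-1-yl)pyrrolidine-1-carboxylate | O=C1N(C(=O)OC(C)(C)C)C[C@@H](CCCC=C)[C@@H]1CCCO[Si](c2ccccc2)(c3ccccc3)C(C)(C)C | intermediate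
15 | tert-butyl bromoacetate | BrCC(=O)OC(C)(C)C | starting material
16 | tert-butyl (3S,4S)-3-(2-tert-butoxy-2-oxoethyl)-3-{3-[(TBDPS)oxy]propyl}-2-oxo-4-(pent-4-en-1-yl)pyrrolidine-1-carboxylate | O=C1N(C(=O)OC(C)(C)C)C[C@@H](CCCC=C)[C@@]1(CC(=O)OC(C)(C)C)CCCO[Si](c2ccccc2)(c3ccccc3)C(C)(C)C | intermediate
17 | tert-butyl (3S,4S)-4-{[(tert-butoxycarbonyl)amino]methyl}-3-{3-[(TBDPS)oxy]propyl}-3-(hydroxymethyl)non-8-enoate | CC(C)(C)OC(=O)NC[C@@H](CCCC=C)[C@@](CO)(CC(=O)OC(C)(C)C)CCCO[Si](c1ccccc1)(c2ccccc2)C(C)(C)C | intermediate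
18 | (3S,4S)-4-(aminomethyl)-3-{3-[(TBDPS)oxy]propyl}-3-(hydroxymethyl)non-8-enoic acid (not isolated) | NC[C@@H](CCCC=C)[C@@](CO)(CC(=O)O)CCCO[Si](c1ccccc1)(c2ccccc2)C(C)(C)C | intermediate
19 | (4S,5S)-4-{3-[(TBDPS)oxy]propyl}-4-(hydroxymethyl)-5-(pent-4-en-1-yl)piperidin-2-one | O=C1NC[C@@H](CCCC=C)[C@](CO)(CCCO[Si](c2ccccc2)(c3ccccc3)C(C)(C)C)C1 | intermediate
20 | (4S,5S)-4-[(benzyloxy)methyl]-4-{3-[(TBDPS)oxy]propyl}-5-(pent-4-en-1-yl)piperidin-2-one | O=C1NC[C@@H](CCCC=C)[C@](COCc2ccccc2)(CCCO[Si](c3ccccc3)(c4ccccc4)C(C)(C)C)C1 | intermediate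
21 | N-SEM derivative of 20 | O=C1N(COCC[Si](C)(C)C)C[C@@H](CCCC=C)[C@](COCc2ccccc2)(CCCO[Si](c3ccccc3)(c4ccccc4)C(C)(C)C)C1 | intermediate
22 | methyl 4-[(3S,4S)-4-[(benzyloxy)methyl]-4-{3-[(TBDPS)oxy]propyl}-6-oxo-1-SEM-piperidin-3-yl]butanoate | O=C1N(COCC[Si](C)(C)C)C[C@@H](CCCC(=O)OC)[C@](COCc2ccccc2)(CCCO[Si](c3ccccc3)(c4ccccc4)C(C)(C)C)C1 | intermediate
23 | (1S,6S,10R)-10-[(benzyloxy)methyl]-10-{3-[(TBDPS)oxy]propyl}-8-SEM-8-azabicyclo[4.3.1]decane-2,9-dione | O=C1CCC[C@@H]2CN(COCC[Si](C)(C)C)C(=O)[C@H]1[C@@]2(COCc3ccccc3)CCCO[Si](c4ccccc4)(c5ccccc5)C(C)(C)C | intermediate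
24 | dimethyl malonate | COC(=O)CC(=O)OC | starting material
25 | paraformaldehyde (formaldehyde source) | C=O | starting material
26 | dimethyl methylidenemalonate | C=C(C(=O)OC)C(=O)OC | intermediate
27 | dimethyl 2-{[(1S,6S,10R)-2,9-dioxo-8-azabicyclo[4.3.1]decan-1-yl]methyl}propanedioate with C10 CH2OBn, C10 (CH2)3OTBDPS and N8 SEM | COC(=O)C(C(=O)OC)C[C@@]12C(=O)N(COCC[Si](C)(C)C)C[C@@H](CCCC1=O)[C@]2(COCc3ccccc3)CCCO[Si](c4ccccc4)(c5ccccc5)C(C)(C)C | intermediate
28 | enol triflate of 27 (C9–OTf, C9=C10) | COC(=O)C(C(=O)OC)C[C@@]12C(=O)N(COCC[Si](C)(C)C)C[C@@H](CCC=C1OS(=O)(=O)C(F)(F)F)[C@]2(COCc3ccccc3)CCCO[Si](c4ccccc4)(c5ccccc5)C(C)(C)C | intermediate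
29 | carbon monoxide | [C-]#[O+] | starting material
30 | tributyl(vinyl)stannane | C=C[Sn](CCCC)(CCCC)CCCC | starting material
31 | dienone (prop-2-enoyl group on C9 of the bicyclic alkene) | COC(=O)C(C(=O)OC)C[C@@]12C(=O)N(COCC[Si](C)(C)C)C[C@@H](CCC=C1C(=O)C=C)[C@]2(COCc3ccccc3)CCCO[Si](c4ccccc4)(c5ccccc5)C(C)(C)C | intermediate
32 | N-(hydroxymethyl) tricyclic enone (not isolated) | COC(=O)C(C(=O)OC)C[C@@]12C(=O)N(CO)C[C@@H](CCC3=C1C(=O)CC3)[C@]2(COCc4ccccc4)CCCO[Si](c5ccccc5)(c6ccccc6)C(C)(C)C | intermediate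
33 | tricyclic enone (rings B, C, D; C15 ketone; N–H lactam; C8 CH2CH(CO2Me)2) | COC(=O)C(C(=O)OC)C[C@@]12C(=O)NC[C@@H](CCC3=C1C(=O)CC3)[C@]2(COCc4ccccc4)CCCO[Si](c5ccccc5)(c6ccccc6)C(C)(C)C | intermediate
34 | (15S)-allylic alcohol of 33 | COC(=O)C(C(=O)OC)C[C@@]12C(=O)NC[C@@H](CCC3=C1[C@@H](O)CC3)[C@]2(COCc4ccccc4)CCCO[Si](c5ccccc5)(c6ccccc6)C(C)(C)C | intermediate
35 | (15S)-allylic methyl carbonate | COC(=O)C(C(=O)OC)C[C@@]12C(=O)NC[C@@H](CCC3=C1[C@@H](OC(=O)OC)CC3)[C@]2(COCc4ccccc4)CCCO[Si](c5ccccc5)(c6ccccc6)C(C)(C)C | intermediate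
36 | tetracyclic C14 gem-diester (rings A–D; C5, C6, C8, C15 as in target) | COC(=O)C1(C(=O)OC)C[C@@]23C(=O)NC[C@@H](CCC4=C2[C@@H]1CC4)[C@]3(COCc5ccccc5)CCCO[Si](c6ccccc6)(c7ccccc7)C(C)(C)C | intermediate
37 | tetracyclic C14 mono-ester, C14 epimer mixture | COC(=O)C1C[C@@]23C(=O)NC[C@@H](CCC4=C2[C@@H]1CC4)[C@]3(COCc5ccccc5)CCCO[Si](c6ccccc6)(c7ccccc7)C(C)(C)C | intermediate
38 | tetracyclic ester, C14 as in target; C21 OBn; chain-end OTBDPS | COC(=O)[C@@H]1C[C@@]23C(=O)NC[C@@H](CCC4=C2[C@@H]1CC4)[C@]3(COCc5ccccc5)CCCO[Si](c6ccccc6)(c7ccccc7)C(C)(C)C | intermediate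
39 | tetracyclic primary alcohol (C2–OH) | COC(=O)[C@@H]1C[C@@]23C(=O)NC[C@@H](CCC4=C2[C@@H]1CC4)[C@]3(COCc5ccccc5)CCCO | intermediate
40 | tetracyclic aldehyde (C2 = CHO) | COC(=O)[C@@H]1C[C@@]23C(=O)NC[C@@H](CCC4=C2[C@@H]1CC4)[C@]3(COCc5ccccc5)CCC=O | intermediate
41 | (S)-4-benzyl-3-propanoyl-1,3-oxazolidin-2-one | CCC(=O)N1[C@@H](Cc2ccccc2)COC1=O | starting material
42 | syn-aldol adduct (C2 R, C18 S; (S)-benzyloxazolidinone imide) | COC(=O)[C@@H]1C[C@@]23C(=O)NC[C@@H](CCC4=C2[C@@H]1CC4)[C@]3(COCc5ccccc5)CC[C@@H](O)[C@H](C)C(=O)N6[C@@H](Cc7ccccc7)COC6=O | intermediate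
43 | C2 TBS ether of 42 | COC(=O)[C@@H]1C[C@@]23C(=O)NC[C@@H](CCC4=C2[C@@H]1CC4)[C@]3(COCc5ccccc5)CC[C@@H](O[Si](C)(C)C(C)(C)C)[C@H](C)C(=O)N6[C@@H](Cc7ccccc7)COC6=O | intermediate
44 | C19 primary alcohol (C2 OTBS; C18 methyl as in target) | COC(=O)[C@@H]1C[C@@]23C(=O)NC[C@@H](CCC4=C2[C@@H]1CC4)[C@]3(COCc5ccccc5)CC[C@@H](O[Si](C)(C)C(C)(C)C)[C@H](C)CO | intermediate
45 | C19 methanesulfonate | COC(=O)[C@@H]1C[C@@]23C(=O)NC[C@@H](CCC4=C2[C@@H]1CC4)[C@]3(COCc5ccccc5)CC[C@@H](O[Si](C)(C)C(C)(C)C)[C@H](C)COS(C)(=O)=O | intermediate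
46 | pentacyclic lactam (C21 OBn, C2 OTBS) | COC(=O)[C@@H]1C[C@@]23C(=O)N4C[C@@H](CCC5=C2[C@@H]1CC5)[C@]3(COCc6ccccc6)CC[C@@H](O[Si](C)(C)C(C)(C)C)[C@H](C)C4 | intermediate
47 | pentacyclic C21 alcohol (C2 OTBS) | COC(=O)[C@@H]1C[C@@]23C(=O)N4C[C@@H](CCC5=C2[C@@H]1CC5)[C@]3(CO)CC[C@@H](O[Si](C)(C)C(C)(C)C)[C@H](C)C4 | intermediate
48 | pentacyclic C21 acetate (C2 OTBS) | COC(=O)[C@@H]1C[C@@]23C(=O)N4C[C@@H](CCC5=C2[C@@H]1CC5)[C@]3(COC(C)=O)CC[C@@H](O[Si](C)(C)C(C)(C)C)[C@H](C)C4 | intermediate
49 | CNP0296366.1 | COC(=O)[C@@H]1C[C@@]23C(=O)N4C[C@@H](CCC5=C2[C@@H]1CC5)[C@]3(COC(C)=O)CC[C@@H](O)[C@H](C)C4 | target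

**Totals**

Total step count: 35. Longest linear sequence: 32 steps (Steps 3–15 and 17–35; the branch through Steps 1 and 2 is of equal length).

**Steps most likely to fail and fallbacks**

Step 15, the Dieckmann-type closure of the bridged ring C, may stall because the lactam and ester positions have similar acidity and the 1,3-diaxial bridge is strained. The fallback sets out from 21 and returns at 23, replacing the Claisen acylation by a Reformatsky-type aldol with samarium diiodide. Lactam 21 is brominated at C8 through its lithium enolate (LiN(iPr)2, THF, −78 °C; then BrCl2CCCl2Br) to give the α-bromo lactam F1. Ozonolysis with reductive work-up (O3, CH2Cl2, −78 °C; PPh3) gives the bromo aldehyde F2. SmI2 (2.5 equiv, THF, −78 °C, high dilution) forms the C8 samarium enolate under neutral conditions, where the aldehyde is not enolised, and this adds to the aldehyde to give the bridged β-hydroxy lactam F3. Dess–Martin periodinane in CH2Cl2 then gives 23.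

Step 23, the palladium-catalysed closure of ring A, forms a strained bicyclo[3.3.0]octene from a tether on the central allyl carbon and could give elimination or attack at C10. The fallback sets out from 33 and returns at 36, replacing the π-allyl pathway by a direct SN2 displacement. Enone 33 is reduced with the (S)-enantiomer of the CBS catalyst and catecholborane to the (15R)-allylic alcohol F4. Tsunoda-type Mitsunobu C-alkylation (Bu3P=CHCN, toluene, 100 °C) then lets the malonate displace the activated hydroxyl with inversion, giving 36.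

Step 32, the nine-membered N-alkylation, may be slow or give O-alkylation or oligomers. The fallback sets out from 44 and returns at 46, replacing SN2 alkylation by reductive N-alkylation through an N-acyliminium ion. Alcohol 44 is oxidised (TEMPO, PhI(OAc)2, CH2Cl2) to the aldehyde F5. BF3·OEt2 and Et3SiH (CH2Cl2, −40 to 0 °C, high dilution) then bring about reversible hemiaminal formation between the lactam N–H and the aldehyde, ionisation and hydride capture to give 46. C18 must be checked for epimerisation through the enamide tautomer.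

**Further compounds**

F1 | step 15 | (4S,5S)-4-[(benzyloxy)methyl]-3-bromo-4-{3-[(TBDPS)oxy]propyl}-5-(pent-4-en-1-yl)-1-SEM-piperidin-2-one (C3 epimers) | O=C1N(COCC[Si](C)(C)C)C[C@@H](CCCC=C)[C@](COCc2ccccc2)(CCCO[Si](c3ccccc3)(c4ccccc4)C(C)(C)C)C1Br
F2 | step 15 | 4-[(3S,4S)-4-[(benzyloxy)methyl]-5-bromo-4-{3-[(TBDPS)oxy]propyl}-6-oxo-1-SEM-piperidin-3-yl]butanal | O=C1N(COCC[Si](C)(C)C)C[C@@H](CCCC=O)[C@](COCc2ccccc2)(CCCO[Si](c3ccccc3)(c4ccccc4)C(C)(C)C)C1Br
F3 | step 15 | (1S,6S,10R)-10-[(benzyloxy)methyl]-10-{3-[(TBDPS)oxy]propyl}-2-hydroxy-8-SEM-8-azabicyclo[4.3.1]decan-9-one (C2 epimers) | OC1CCC[C@@H]2CN(COCC[Si](C)(C)C)C(=O)[C@H]1[C@@]2(COCc3ccccc3)CCCO[Si](c4ccccc4)(c5ccccc5)C(C)(C)C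
F4 | step 23 | (15R)-allylic alcohol, C15 epimer of 34 | COC(=O)C(C(=O)OC)C[C@@]12C(=O)NC[C@@H](CCC3=C1[C@H](O)CC3)[C@]2(COCc4ccccc4)CCCO[Si](c5ccccc5)(c6ccccc6)C(C)(C)C
F5 | step 32 | C19 aldehyde corresponding to 44 | COC(=O)[C@@H]1C[C@@]23C(=O)NC[C@@H](CCC4=C2[C@@H]1CC4)[C@]3(COCc5ccccc5)CC[C@@H](O[Si](C)(C)C(C)(C)C)[C@H](C)C=O
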